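In teal the target came more slowly than the substrate reacted: at 2.50 min the target stood at 11.6%, against 84.9% of the substrate reacted.

| setting | teal | autumn | midnight | winter |
|---|---|---|---|---|
| substrate | 0.30 M | 0.30 M | 0.60 M | 1.2 M |
| partner | 0.21 M | 0.315 M | 0.315 M | 0.315 M |
| remark | run made earlier |  |  |  |
| time |  | 12 min | 12 min | 12 min |

- teal (time / min: target / %, substrate / %): 0.500: 1.1, 67.7; 1.33: 4.2, 36.6; 2.50: 11.6, 15.1; 4.00: 17.1, 4.8; 6.00: 23.0, 0.5; 8.00: 25.7, 0.3

(scatter of a reading: 0.5 percentage points)

- percent here means substrate units held: one homo product counts as two
- what is said of target includes crystals
- crystals is a solid; its amount is given per volume of the solution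
- reactions considered so far: substrate -> intermediate; partner + intermediate -> target; 2 intermediate -> homo product; crystals <-> target; substrate -> decomposition product
- the concentration of target that is asked is that of its free form alone
- "hardly changes" means that all values lie within two and a half points (for a concentration: within two and a half percent of the largest)

- [target] (only what is free in solution) at the end for autumn, midnight, winter, in this order
- the shape of the row from first to last (rises, then falls / rises all the way / falls all the way / falls, then rises / hardly changes)

I read the teal table down. The early rows show that gap, and the reactions considered put the difference in intermediate, homo product and decomposition product. The last rows show the substrate down to 0.3% at 8.00 min. The target was still up 2.7 percentage points on the row before, against a scatter of 0.5 points.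

Then I read the last target value in concentration. It gives 0.0771 M. I called this the teal mark: the total target, crystals counted, that teal was seen to hold. But the table counts crystals inside the target, so it does not show the free [target].

Autumn has the substrate of teal, 1.50 times its partner, and 12 min against 8.00 min. I expected autumn to pass the mark. Midnight and winter hold 0.60 M and 1.2 M of substrate.

My zero was the flat row. At one temperature, with crystals in balance with the solution, the free [target] equals the solubility limit, and the charge does not enter it. So the free reading was the one to watch, not the total. I committed to a flat row, and to no level, since teal gives none.

The forecast did give a level: 0.07 M, 0.07 M and 0.07 M, with the shape "hardly changes". Its ground was this: “I assume saturation was reached at or below that level”.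

The flask gave 0.0220 M, 0.0220 M and 0.0220 M, a row that hardly changes. The shape held, and the level stood below the forecast.

    substrate → intermediate (k = 0.0129 s⁻¹)
    partner + intermediate → target (k = 0.00907 M⁻¹ s⁻¹)
    2 intermediate → homo product (k = 0.0133 M⁻¹ s⁻¹)
    crystals ⇌ target, rate k4*(cs4 - [target]) while solid is left; crystals form when [target] > cs4 (solubility = 22.0 mM, k = 1.67 s⁻¹)
    substrate → decomposition product (k = 6.72 × 10⁻⁶ s⁻¹)

At 12.0 min autumn held 0.125 M of target, crystals counted, which is 1.62 times the teal mark. Winter held 0.219 M, or 2.84 times the mark, with the same free [target] of 0.0220 M. In autumn the exchange between crystals and target relaxes in 0.599 s, far shorter than the 3.97 min by which half of the crystal growth up to the asked time was done. At 12.0 min autumn, each step taken net, made dissolved target and used it up, going into crystals included, at a ratio of 0.998, with crystals at 34.4% of the substrate charged.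

(The readings are simulated with constants of no real substance; noise was put on by code.)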